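All runs are simulated for an exercise; noise was put on by code.

How high does right-handed product stand in the flask by 15 min, and when does it pass the level asked?

| flask | left-handed substrate | right-handed substrate | partner | remark | time |
|---|---|---|---|---|---|
| epsilon | 0.13 M | 0.13 M | 0.40 M (fed, over 80 s) | run made earlier; the fed solution adds 1.0 times the starting volume |  |
| beta | 0.30 M | 0.30 M | 0.40 M (fed, over 80 s) | run made earlier; the fed solution adds 1.0 times the starting volume |  |
| alpha | 0.20 M | 0.20 M | 0.80 M (fed, over 80 s) | run made earlier; the fed solution adds 1.0 times the starting volume |  |
| flask | 0.20 M | 0.20 M | 0.400 M (fed, over 80 s) | the fed solution adds 1.0 times the starting volume | 15 min |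

| run | time / min | right-handed product / % | left-handed product / % |
|---|---|---|---|
| epsilon | 4.00 | 6.7 | 33.4 |
| epsilon | 5.00 | 7.7 | 37.2 |
| epsilon | 6.00 | 9.0 | 40.1 |
| epsilon | 8.00 | 11.5 | 43.9 |
| epsilon | 10.0 | 13.7 | 46.1 |
| beta | 4.00 | 5.6 | 28.7 |
| beta | 5.00 | 6.4 | 32.5 |
| beta | 6.00 | 7.0 | 35.4 |
| beta | 8.00 | 8.8 | 38.4 |
| beta | 10.0 | 9.3 | 40.5 |
| alpha | 4.00 | 10.9 | 44.3 |
| alpha | 5.00 | 14.0 | 46.6 |
| alpha | 6.00 | 16.2 | 47.5 |
| alpha | 8.00 | 20.3 | 49.3 |
| alpha | 10.0 | 23.6 | 49.7 |

(standard deviation of a reading: 0.3 percentage points)

1. time up to 15 min at which right-handed product stands highest
2. the amount of right-handed product, in percent of the left-handed substrate and right-handed substrate together charged, at that time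
3. the first time at which right-handed product reaches 11%, in the same percent, in min

- partner is single-handed; left-handed substrate and right-handed substrate are mirror images of each other, charged as a racemate, each of them at the stated concentration
- every charge counts on the volume at the start, and the solution that is fed holds the whole dose
- the handed part of partner does not stay in what it makes, so the products of the two hands are mirror images too

- We take each hand's rate as proportional to its substrate and to partner. Both hands then see the same partner at every moment, whatever the feed does.
- So we carry the selectivity factor: the logarithm of the left-handed fraction remaining over the logarithm of the right-handed fraction remaining. The last beta reading gives 8.07.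
- Start: in the flask, right-handed product climbs at 12.4% of the left-handed slope.
- Knee: the flask lies between epsilon and beta in substrate, at equal partner. Interpolating at 10.0 min gives right-handed product 11.9%. That leaves a right-handed fraction of 76.2%, so the factor puts the left-handed fraction at 11.2%.
- Order: the flask's partner charge is twice one hand's charge, so once the feed is in, partner equals the two substrates together. At 10.0 min we reckon it exceeds right-handed substrate by 14.7%. From there one concentration nearly serves for both, the rate is close to second order, and we take the inverse right-handed fraction to climb in a nearly straight line.
- Slope: alpha's right-handed decay, divided by its mean partner and scaled to the flask's diluted substrate, gives 0.0241 min⁻¹.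
- Our reckoning: the flask passes the level at 8.76 min and reaches 15.1% at 15 min. That is still rising, below the level of 50.0% that the partner left over from the left-handed hand allows.
- The forecast says 15 min, 14.9% and 9.4 min, on the ground “Right-handed product therefore keeps rising”; its time is later than ours and its top lower.
- The flask gives 15.0 min, 15.2% and 9.10 min.

    partner + left-handed substrate → left-handed product (k = 0.0310 M⁻¹ s⁻¹)
    partner + right-handed substrate → right-handed product (k = 0.00386 M⁻¹ s⁻¹)

- At 2.58 min the flask's left-handed substrate has a half-life of 2.6 min, against 21 min for right-handed substrate. At 15.0 min the left-handed step draws partner at 0.63 of the right-handed rate. With 8.07, the 5.5% of its charge of left-handed substrate remaining goes with 69.8% of right-handed, and 70% of that charge stands.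
- In the neighbour charged with 0.10 M of partner, 61% of the left-handed substrate charged remains at 15.0 min, and 8.07 turns that into 2.97% right-handed product. The neighbour holds 2.97%.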